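Ring A is the sulfated ring, ring B the central ring and ring C the terminal ring, each numbered from its oxygen-bearing carbon. Everything rests on cutting the bond between the B–C ether oxygen and carbon 1 of ring C. Ring C carries bromine only ortho and para to its single oxygen (carbons 2 and 4), so it can arrive as bare benzyne and be brominated afterwards. The B–C oxygen, buried on carbon 2 of ring B between the A–B ether oxygen and the carbon-3 bromine, is reached by this small, metal-free electrophile. In one operation the phenoxide of the A–B pentabromophenol (ring-A oxygen masked as methyl ether) is O-arylated. Demethylation, fluorosulfation, ring-C dibromination and sulfate unmasking follow.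

Key step: step 5

Remarks on the chemistry:
- Numbering used below: ring A carbon 1 bears the sulfate oxygen, carbon 2 the ether oxygen to ring B, carbons 3 and 5 bromine. Ring B carbon 1 bears the ether oxygen to ring A, carbon 2 the ether oxygen to ring C, carbons 3 to 5 bromine, carbon 6 hydrogen. Ring C carbon 1 bears the ether oxygen, carbons 2 and 4 bromine.
- The target has no stereocentre and no stable chiral axis, so no stereocontrol is needed.
- The target is drawn as the free hydrogen sulfate. The last step is written to give this acid form by cold acidification of the cesium salt; the salt is the form in which the compound would be stored.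

Step 1
Reactants: 1 guaiacol (2-methoxyphenol)
Product: 3 2,4-dibromo-6-methoxyphenol, via 2-bromo-6-methoxyphenol 2 (not isolated)
Conditions: NBS (2.05 equiv), i-Pr2NH (10 mol%), CH2Cl2, 0 °C → rt
Reagents that add atoms: N-bromosuccinimide, O=C1CCC(=O)N1Br
Why: Amine-catalysed electrophilic aromatic bromination directed by the free hydroxyl: the N-bromoamine, hydrogen-bonded to the phenol OH, should deliver the first bromine ortho to OH (giving 2) and the second equivalent should enter para to OH, the stronger donor, while the position para to the weaker methoxy donor stays free.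

Step 2
Reactants: 3 2,4-dibromo-6-methoxyphenol; 4 5-bromo-2-fluorobenzaldehyde
Product: 5 5-bromo-2-(2,4-dibromo-6-methoxyphenoxy)benzaldehyde
Conditions: K2CO3, DMAc, 120 °C, under nitrogen
Reagents that add atoms: none
Why: SNAr (addition–elimination): the fluoride of 4 is activated by the ortho formyl group and is displaced by the phenoxide of 3, whereas the C–Br bond of 4 (meta to CHO) and the bromines of 3 are not activated.

Step 3
Reactants: 5 5-bromo-2-(2,4-dibromo-6-methoxyphenoxy)benzaldehyde
Product: 7 5-bromo-2-(2,4-dibromo-6-methoxyphenoxy)phenol, via 5-bromo-2-(2,4-dibromo-6-methoxyphenoxy)phenyl formate 6 (not isolated)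
Conditions: mCPBA, CH2Cl2, 40 °C; then Et3N, MeOH, rt
Reagents that add atoms: meta-chloroperoxybenzoic acid, O=C(OO)c1cccc(Cl)c1
Why: Baeyer–Villiger (Dakin-type) oxidation: in the Criegee adduct the aryl group, made migration-prone by its ortho aryloxy oxygen, should migrate in preference to hydride to give formate 6, which mild methanolysis cleaves to the phenol.

Step 4
Reactants: 7 5-bromo-2-(2,4-dibromo-6-methoxyphenoxy)phenol
Product: 9 2,3,4-tribromo-6-(2,4-dibromo-6-methoxyphenoxy)phenol (A–B phenol), via 4,5-dibromo-2-(2,4-dibromo-6-methoxyphenoxy)phenol 8 (not isolated)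
Conditions: Br2 (2.1 equiv), NaOAc, AcOH, rt
Reagents that add atoms: bromine, BrBr
Why: Electrophilic aromatic bromination of the only free phenol: bromine should enter para (carbon 5 of ring B, giving 8) and then ortho (carbon 3 of ring B) to the hydroxyl on carbon 2 in buffered acetic acid, while carbon 6 of ring B (meta to OH) and the dibromoanisole ring A are far less reactive at this stoichiometry.

Step 5
Reactants: 9 2,3,4-tribromo-6-(2,4-dibromo-6-methoxyphenoxy)phenol; 10 2-(trimethylsilyl)phenyl triflate
Product: 12 1,5-dibromo-3-methoxy-2-(3,4,5-tribromo-2-phenoxyphenoxy)benzene, via benzyne 11 (not isolated)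
Conditions: CsF (3 equiv), MeCN, rt; 10 (1.5 equiv) added slowly
Reagents that add atoms: none
Why: Fluoride attacks silicon of 10 and triflate leaves in a 1,2-elimination to give benzyne 11; the cesium phenoxide of 9 (formed by CsF) adds through the oxygen on carbon 2 of ring B to the strained triple bond, and the resulting aryl anion on carbon 2 of ring C is protonated by acetonitrile or by remaining phenol. The closest known reaction is the fluoride-induced O-arylation of phenols with 2-(trimethylsilyl)aryl triflates, which runs at room temperature without metal and tolerates aryl halides and ortho substituents. One skeletal bond (B–C ether oxygen to carbon 1 of ring C) forms, no ring closes and no stereocentre is created. The step needs O- over C-arylation, which is secured because every ortho and para carbon of the phenoxide ring (carbons 1, 3 and 5 of ring B) is substituted, and it needs the five C–Br bonds to stay intact, which the metal-free conditions ensure. Benzyne is symmetrical, so no regiochemical question arises at the aryne, and slow addition of 10 keeps its concentration low so that capture by the weakly nucleophilic, doubly flanked phenoxide should outrun self-consumption of benzyne.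

Step 6
Reactants: 12 1,5-dibromo-3-methoxy-2-(3,4,5-tribromo-2-phenoxyphenoxy)benzene
Product: 14 3,5-dibromo-2-(3,4,5-tribromo-2-phenoxyphenoxy)phenol, via dibromo[3,5-dibromo-2-(3,4,5-tribromo-2-phenoxyphenoxy)phenoxy]borane 13 (not isolated)
Conditions: BBr3 (3 equiv), CH2Cl2, −78 °C → rt; then H2O
Reagents that add atoms: none
Why: Lewis-acid ether cleavage: BBr3 complexes the only alkyl aryl ether oxygen and bromide removes the methyl group by nucleophilic substitution at carbon to give borate 13, hydrolysed on work-up, while the diaryl ether and C–Br bonds are not touched.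

Step 7
Reactants: 14 3,5-dibromo-2-(3,4,5-tribromo-2-phenoxyphenoxy)phenol
Product: 15 3,5-dibromo-2-(3,4,5-tribromo-2-phenoxyphenoxy)phenyl fluorosulfate
Conditions: SO2F2 (balloon), Et3N, CH2Cl2, rt
Reagents that add atoms: sulfuryl fluoride, O=S(=O)(F)F
Why: Sulfur(VI) fluoride exchange: the triethylammonium phenoxide displaces one fluoride of SO2F2, and the reaction should stop at the aryl fluorosulfate because this is far less electrophilic than the gas.

Step 8
Reactants: 15 3,5-dibromo-2-(3,4,5-tribromo-2-phenoxyphenoxy)phenyl fluorosulfate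
Product: 17 3,5-dibromo-2-[3,4,5-tribromo-2-(2,4-dibromophenoxy)phenoxy]phenyl fluorosulfate, via 3,5-dibromo-2-[3,4,5-tribromo-2-(4-bromophenoxy)phenoxy]phenyl fluorosulfate 16 (not isolated)
Conditions: Br2 (2.2 equiv), Fe powder (5 mol%), CH2Cl2, 0 °C → rt
Reagents that add atoms: bromine, BrBr
Why: Electrophilic aromatic bromination: ring C is the only ring free of bromine and is activated by its ether oxygen alone, so bromine should enter para (carbon 4 of ring C, giving 16) and then ortho (carbon 2 of ring C), while ring A (fluorosulfate plus two Br), carbon 6 of ring B (a ring with three Br) and carbon 6 of ring C (two meta Br after the second substitution) are much less reactive and the acid-stable fluorosulfate should survive.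

Step 9
Reactants: 17 3,5-dibromo-2-[3,4,5-tribromo-2-(2,4-dibromophenoxy)phenoxy]phenyl fluorosulfate
Product: 20 bromoiesol A sulfate (3,5-dibromo-2-[3,4,5-tribromo-2-(2,4-dibromophenoxy)phenoxy]phenyl hydrogen sulfate), via N-({3,5-dibromo-2-[3,4,5-tribromo-2-(2,4-dibromophenoxy)phenoxy]phenoxy}sulfonyloxy)benzamide 18 (not isolated), via cesium 3,5-dibromo-2-[3,4,5-tribromo-2-(2,4-dibromophenoxy)phenoxy]phenyl sulfate 19 (not isolated)
Conditions: PhC(O)NHOH (1.5 equiv), Cs2CO3, DMSO–H2O, rt; then 1 M HCl, EtOAc, 0 °C
Reagents that add atoms: benzohydroxamic acid, O=C(NO)c1ccccc1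
Why: Fluorosulfate-to-sulfate conversion by SuFEx and Lossen rearrangement: the hydroxamate oxygen displaces fluoride at sulfur to give 18, whose N-deprotonation triggers Lossen rearrangement with the aryl sulfate monoester 19 as leaving group (the phenyl isocyanate is hydrolysed in the aqueous medium to aniline and CO2), and cold acid then gives the hydrogen sulfate.

Compound list
1 | guaiacol (2-methoxyphenol) | COc1ccccc1O | starting material
2 | 2-bromo-6-methoxyphenol | COc1cccc(Br)c1O | intermediate (not isolated)
3 | 2,4-dibromo-6-methoxyphenol | COc1cc(Br)cc(Br)c1O | intermediate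
4 | 5-bromo-2-fluorobenzaldehyde | O=Cc1cc(Br)ccc1F | starting material
5 | 5-bromo-2-(2,4-dibromo-6-methoxyphenoxy)benzaldehyde | COc1cc(Br)cc(Br)c1Oc1ccc(Br)cc1C=O | intermediate
6 | 5-bromo-2-(2,4-dibromo-6-methoxyphenoxy)phenyl formate | COc1cc(Br)cc(Br)c1Oc1ccc(Br)cc1OC=O | intermediate (not isolated)
7 | 5-bromo-2-(2,4-dibromo-6-methoxyphenoxy)phenol | COc1cc(Br)cc(Br)c1Oc1ccc(Br)cc1O | intermediate
8 | 4,5-dibromo-2-(2,4-dibromo-6-methoxyphenoxy)phenol | COc1cc(Br)cc(Br)c1Oc1cc(Br)c(Br)cc1O | intermediate (not isolated)
9 | 2,3,4-tribromo-6-(2,4-dibromo-6-methoxyphenoxy)phenol (A–B phenol) | COc1cc(Br)cc(Br)c1Oc1cc(Br)c(Br)c(Br)c1O | intermediate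
10 | 2-(trimethylsilyl)phenyl triflate | C[Si](C)(C)c1ccccc1OS(=O)(=O)C(F)(F)F | starting material
11 | benzyne | C1=CC=CC#C1 | intermediate (not isolated)
12 | 1,5-dibromo-3-methoxy-2-(3,4,5-tribromo-2-phenoxyphenoxy)benzene | COc1cc(Br)cc(Br)c1Oc1cc(Br)c(Br)c(Br)c1Oc1ccccc1 | intermediate
13 | dibromo[3,5-dibromo-2-(3,4,5-tribromo-2-phenoxyphenoxy)phenoxy]borane | BrB(Br)Oc1cc(Br)cc(Br)c1Oc1cc(Br)c(Br)c(Br)c1Oc1ccccc1 | intermediate (not isolated)
14 | 3,5-dibromo-2-(3,4,5-tribromo-2-phenoxyphenoxy)phenol | Oc1cc(Br)cc(Br)c1Oc1cc(Br)c(Br)c(Br)c1Oc1ccccc1 | intermediate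
15 | 3,5-dibromo-2-(3,4,5-tribromo-2-phenoxyphenoxy)phenyl fluorosulfate | O=S(=O)(F)Oc1cc(Br)cc(Br)c1Oc1cc(Br)c(Br)c(Br)c1Oc1ccccc1 | intermediate
16 | 3,5-dibromo-2-[3,4,5-tribromo-2-(4-bromophenoxy)phenoxy]phenyl fluorosulfate | O=S(=O)(F)Oc1cc(Br)cc(Br)c1Oc1cc(Br)c(Br)c(Br)c1Oc1ccc(Br)cc1 | intermediate (not isolated)
17 | 3,5-dibromo-2-[3,4,5-tribromo-2-(2,4-dibromophenoxy)phenoxy]phenyl fluorosulfate | O=S(=O)(F)Oc1cc(Br)cc(Br)c1Oc1cc(Br)c(Br)c(Br)c1Oc1ccc(Br)cc1Br | intermediate
18 | N-({3,5-dibromo-2-[3,4,5-tribromo-2-(2,4-dibromophenoxy)phenoxy]phenoxy}sulfonyloxy)benzamide | O=C(NOS(=O)(=O)Oc1cc(Br)cc(Br)c1Oc1cc(Br)c(Br)c(Br)c1Oc1ccc(Br)cc1Br)c1ccccc1 | intermediate (not isolated)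
19 | cesium 3,5-dibromo-2-[3,4,5-tribromo-2-(2,4-dibromophenoxy)phenoxy]phenyl sulfate | [Cs+].[O-]S(=O)(=O)Oc1cc(Br)cc(Br)c1Oc1cc(Br)c(Br)c(Br)c1Oc1ccc(Br)cc1Br | intermediate (not isolated)
20 | bromoiesol A sulfate (3,5-dibromo-2-[3,4,5-tribromo-2-(2,4-dibromophenoxy)phenoxy]phenyl hydrogen sulfate) | O=S(=O)(O)Oc1cc(Br)cc(Br)c1Oc1cc(Br)c(Br)c(Br)c1Oc1ccc(Br)cc1Br | target

Total step count: 9. Longest linear sequence: 9 steps (1 → 20); 4 and 10 are commercial and enter directly.

Steps most likely to fail

1. Step 8 (dibromination of ring C). The second substitution, ortho to the ether oxygen on a ring C that already carries its para bromine, is slow. Forcing it may erode site selectivity (bromine entering at carbon 6 of ring B, on ring A, or a third time on ring C) or let the Lewis acid activate the S–F bond. The fallback sets out from 9, does not use the benzyne step, and brings ring C in already dibrominated. Bis(2,4-dibromophenyl)iodonium chloride F1 would be made from 1,3-dibromobenzene and iodyl sulfate in sulfuric acid (substitution para to one bromine and ortho to the other), followed by precipitation with chloride. The sodium phenoxide of 9 and F1 (NaOH, dioxane–H2O, 80 °C) should give, by metal-free ligand coupling at iodine(III), 1,5-dibromo-2-[3,4,5-tribromo-2-(2,4-dibromophenoxy)phenoxy]-3-methoxybenzene F2. BBr3 in CH2Cl2 should then give the free phenol bromoiesol A F3, and SO2F2/Et3N should convert F3 into 17, where the route is rejoined before step 9.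

2. Step 5 (aryne O-arylation). The doubly flanked, weakly basic phenoxide may add too slowly, so that benzyne is consumed by itself or by solvent-derived anions. The aryl anion formed on ring C may also abstract bromine from the neighbouring carbon 3 of ring B in place of being protonated. The fallback sets out from 9: O-phenylation with diphenyliodonium triflate (t-BuOK, THF, rt to 40 °C) is a ligand coupling at iodine(III) that tolerates ortho-disubstituted phenoxides and aryl bromides and involves no free aryl anion. It should give 12 directly, where the route is rejoined; no new compound is made.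

3. Step 3 (Baeyer–Villiger oxidation). Hydride may migrate in place of the aryl group, which is deactivated by bromine and carries only an aryloxy donor, so that the aldehyde is oxidised to the carboxylic acid. The fallback sets out from 3: SNAr with 4-bromo-1-fluoro-2-nitrobenzene (K2CO3, DMF, 60 °C) should give 1,5-dibromo-2-(4-bromo-2-nitrophenoxy)-3-methoxybenzene F4. Fe/NH4Cl (EtOH–H2O, 80 °C) should reduce it, without loss of bromine, to 5-bromo-2-(2,4-dibromo-6-methoxyphenoxy)aniline F5. Diazotisation (NaNO2, aqueous H2SO4/AcOH, 0 °C) should give 5-bromo-2-(2,4-dibromo-6-methoxyphenoxy)benzenediazonium hydrogen sulfate F6, which is hydrolysed (Cu(NO3)2/Cu2O in water at rt, or hot dilute H2SO4) to phenol 7, where the route is rejoined before step 4.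

Further compounds
F1 | step 8 | bis(2,4-dibromophenyl)iodonium chloride | Brc1ccc([I+]c2ccc(Br)cc2Br)c(Br)c1.[Cl-]
F2 | step 8 | 1,5-dibromo-2-[3,4,5-tribromo-2-(2,4-dibromophenoxy)phenoxy]-3-methoxybenzene | COc1cc(Br)cc(Br)c1Oc1cc(Br)c(Br)c(Br)c1Oc1ccc(Br)cc1Br
F3 | step 8 | bromoiesol A (3,5-dibromo-2-[3,4,5-tribromo-2-(2,4-dibromophenoxy)phenoxy]phenol) | Oc1cc(Br)cc(Br)c1Oc1cc(Br)c(Br)c(Br)c1Oc1ccc(Br)cc1Br
F0 | step 5 | none | none
F4 | step 3 | 1,5-dibromo-2-(4-bromo-2-nitrophenoxy)-3-methoxybenzene | COc1cc(Br)cc(Br)c1Oc1ccc(Br)cc1[N+](=O)[O-]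
F5 | step 3 | 5-bromo-2-(2,4-dibromo-6-methoxyphenoxy)aniline | COc1cc(Br)cc(Br)c1Oc1ccc(Br)cc1N
F6 | step 3 | 5-bromo-2-(2,4-dibromo-6-methoxyphenoxy)benzenediazonium hydrogen sulfate | COc1cc(Br)cc(Br)c1Oc1ccc(Br)cc1[N+]#N.OS(=O)(=O)[O-]
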